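**Assumption:** the target, PhCH2–S–S–S–CH2–S–S–S–CH2Ph, has no stereocentre and is achiral, so there is no enantiomer to control; the SMILES is taken as written.

## Retrosynthetic overview

1. The target is CH2(S–S–S–CH2Ph)2; it is acyclic, so no ring is formed at any stage.
2. Key disconnection: both central CH2–S bonds (carbon–heteroatom bonds, made by acetal-type C–O → C–S exchange). This gives two benzyl hydrotrisulfide units, masked as the S-acetyl trisulfide, plus dimethoxymethane as the CH2 donor.
3. Acetyl benzyl trisulfide: S–S disconnection to benzyl chlorodisulfide and thioacetic acid.
4. Benzyl chlorodisulfide: S–S disconnection to benzyl mercaptan and sulfur dichloride.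

## Route

Step 1
Reactants: 1 benzyl mercaptan (phenylmethanethiol); 2 sulfur dichloride
Product: 3 benzyl chlorodisulfide (benzyldisulfanyl chloride, PhCH2–S–S–Cl)
Conditions: 1 added dropwise to SCl2 (4 equiv, freshly distilled), Et2O, −78 °C, 1 h, N2 sweep; volatiles and excess SCl2 removed at 0 °C in vacuo; used crude at once
Reagents that add atoms: sulfur dichloride, ClSCl
Why: Sulfenylation of a thiol by SCl2 (S–S bond formation by substitution at sulfur); inverse addition into excess SCl2 at −78 °C stops at the mono-substitution product and suppresses dibenzyl trisulfide.

Step 2
Reactants: 3 benzyl chlorodisulfide; 4 thioacetic acid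
Product: 5 acetyl benzyl trisulfide (PhCH2–S–S–S–C(O)CH3)
Conditions: AcSH (1.05 equiv), Et2O, −78 → 0 °C, N2 sweep, 1 h; short silica plug (hexane/CH2Cl2), kept cold and dark
Reagents that add atoms: thioacetic acid, CC(=O)S
Why: Nucleophilic substitution at the S–Cl sulfur by the thioacid (the thiol plus chlorodisulfide coupling used for unsymmetrical trisulfides), giving an acyl trisulfide that carries the intact Bn–S–S–S chain in a storable, non-nucleophilic form.

Step 3
Reactants: 5 acetyl benzyl trisulfide (2.1 equiv); 6 dimethoxymethane (1.0 equiv)
Product: 9 1,7-dibenzyl-4-carbaheptasulfane [bis(benzyltrisulfanyl)methane], via benzyl hydrotrisulfide 7 (not isolated), via benzyl methoxymethyl trisulfide 8 (not isolated)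
Conditions: CH2(OMe)2, HCl (3 M in MeOH)/CH2Cl2 1:2, 0 °C → rt, 16 h, N2, dark; aqueous wash, silica (hexane/CH2Cl2), no amine or phosphine contact
Reagents that add atoms: dimethoxymethane, COCOC
Why: Proposed new method: acid-mediated deacetylative "perthioacetalisation", in which HCl/MeOH transesterifies the S-acetyl group to release hydrotrisulfide 7 at low steady-state concentration (as known for acyl disulfides giving hydrodisulfides) while the same acid ionises dimethoxymethane to the methoxymethyl cation, which the terminal sulfur of 7 (an α-effect nucleophile that stays un-ionised under acid, so the polysulfide chain is not scrambled by thiolate attack) captures to give O,S-acetal 8, and loss of methanol from 8 gives a sulfur-stabilised carbenium ion that a second 7 traps, so both central CH2–S bonds are formed in one flask; the closest known reaction type is the acid-catalysed dithioacetalisation of formaldehyde acetals with thiols.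

## Compound list

1 | benzyl mercaptan (phenylmethanethiol) | SCc1ccccc1 | starting material
2 | sulfur dichloride | ClSCl | starting material
3 | benzyl chlorodisulfide (benzyldisulfanyl chloride) | ClSSCc1ccccc1 | intermediate
4 | thioacetic acid | CC(=O)S | starting material
5 | acetyl benzyl trisulfide (S-acetyl benzyltrisulfane) | CC(=O)SSSCc1ccccc1 | intermediate
6 | dimethoxymethane | COCOC | starting material
7 | benzyl hydrotrisulfide (benzyltrisulfane, PhCH2–S–S–S–H; not isolated) | SSSCc1ccccc1 | intermediate
8 | benzyl methoxymethyl trisulfide (PhCH2–S–S–S–CH2–OCH3; not isolated) | COCSSSCc1ccccc1 | intermediate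
9 | 1,7-dibenzyl-4-carbaheptasulfane | c1ccc(CSSSCSSSCc2ccccc2)cc1 | target

## Step count and risks

Total step count: 3. Longest linear sequence: 3.

The three steps most likely to fail, in order of risk:

**Step 3 (the proposed new step).** Free hydrotrisulfide 7 may lose H2S or sulfur faster than it is trapped. That would give dibenzyl polysulfides and lower homologues such as Bn–S–S–CH2–S–S–S–Bn, which are hard to separate from 9. The fallback uses known chemistry only, sets out from 3 and comes back to the route at 9. Dibromomethane and potassium thioacetate (2.1 equiv, DMF, rt) give bis(acetylthio)methane F1. HCl/MeOH at rt removes both acetyl groups to give methanedithiol F2, which is handled as a cold ether solution. F2 (1 equiv) is then added to 3 (2 equiv) in Et2O at −78 → 0 °C. This is the established thiol plus chlorodisulfide coupling to trisulfides. Here the central sulfurs arrive on the carbon, the final bonds formed are S–S, and no hydrotrisulfide is involved.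

**Step 1.** The chlorodisulfide 3 may over-react to dibenzyl trisulfide, or be chlorinated or cleaved at the benzylic position by Cl2 present in aged SCl2. The fallback reverses the roles of the two sulfur partners, sets out from 1 and comes back at 5. Thioacetic acid 4 is added to excess SCl2 2 (Et2O, −78 °C) to give acetyl chlorodisulfide F3. After the excess SCl2 is stripped, F3 is treated with 1 (Et2O, −78 → 0 °C) to give 5. The benzylic thiol then acts only as the nucleophile and no benzyl sulfur chloride is ever made.

**Step 2.** The coupling of 3 with thioacetic acid under HCl evolution may scramble the sulfur chain, giving di- and tetrasulfide contaminants of 5. The fallback replaces the chloride by an isolable, crystalline sulfur-transfer reagent, sets out from 1 and comes back at 5. Phthalimide and SCl2 2 (DMF, rt) give N,N'-thiobisphthalimide F4. F4 with 1 (1 equiv, CH2Cl2, rt) gives N-(benzyldisulfanyl)phthalimide F5, which can be recrystallised and stored. F5 with thioacetic acid 4 (CH2Cl2, rt) gives 5 under neutral conditions.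

## Further compounds

F1 | step 3 | bis(acetylthio)methane (S,S'-methylene diethanethioate) | CC(=O)SCSC(C)=O
F2 | step 3 | methanedithiol | SCS
F3 | step 1 | acetyl chlorodisulfide (acetyldisulfanyl chloride) | CC(=O)SSCl
F4 | step 2 | N,N'-thiobisphthalimide | O=C1c2ccccc2C(=O)N1SN1C(=O)c2ccccc2C1=O
F5 | step 2 | N-(benzyldisulfanyl)phthalimide | O=C1c2ccccc2C(=O)N1SSCc1ccccc1
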